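Assumption: 2,4-dihydroxy-6-methoxybenzaldehyde (1) is treated as a catalogue compound.

## Analysis of the target

The target, Ebenfuran VI (16), is a 2-aryl-1-benzofuran-3-carbaldehyde. Ring A is the benzo ring (C3a, C4, C5, C6, C7, C7a), ring B the furan (O1, C2, C3, C3a, C7a) and ring C the 4-hydroxy-2-methoxyphenyl group on C2. Ring A is substituted everywhere but C7: a free hydroxyl at C4, the 3-hydroxy-3-methylbutyl chain at C5 and a methoxyl at C6. Three ring A oxygens (on C4, C6 and C7a) in a phloroglucinol pattern must therefore be told apart as free phenol, methyl ether and furan oxygen. There is no stereocenter and no olefin geometry in 16, so the problems are regiochemical and chemoselective only. The sensitive groups are the aldehyde (peri to the C4 hydroxyl and next to the ortho-substituted ring C), two oxidisable phenols on electron-rich rings, and the tertiary alcohol, which strong acid could ionise and the C4 hydroxyl could then capture as a chroman. The hard part is to place one carbon on the crowded C3 without touching C7 or ring C, which an electrophilic formylation of a finished 2-arylbenzofuran could also reach, while the three ring A oxygens stay differentiated. The strategy rests on O1, C2 and C3 being contiguous with exactly one carbon on C3: if the oxygen on C7a carries that carbon as a methoxymethyl group and C3a carries an arylalkyne, closing O1–C2 can pass the carbon from O1 to C3.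

## Retrosynthetic reasoning

**16 from 14 (through 15).** Only O–acyl and O–Si bonds are cut last. Both phenols, on C4 and on C4′, are carried as pivalates, so one carbonate methanolysis frees them to give 15, and acidification of the same flask removes the silyl group. A benzyl ether on ring C was avoided because its hydrogenolysis would have to be run beside the aldehyde and the furan double bond.

**14 from 13.** The formyl group is traced back to a C3–CH2OCH3 group. This benzylic ether sits on a very electron-rich heteroarene, so hydride abstraction by a quinone oxidant in the presence of water should convert it to the aldehyde. This choice lets the C3 carbon enter the molecule as part of an ordinary acetal protecting group.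

**13 from 12 (key disconnection).** The O1–C2 bond and the C3–CH2 bond are cut together. This leads to diarylalkyne 12, in which the ring A oxygen para to the side chain bears the methoxymethyl group and the ring A carbon between the two oxygens bears the alkyne. Cutting here builds ring B and installs the C3 carbon in one catalytic isomerisation, with no reagent-derived atoms. The forward step must make the acetal oxygen, and not the pivalate oxygen on the other ortho carbon or the ring C methoxyl, add to the alkyne, and must then move the methoxymethyl group from oxygen to C3.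

**12 from 9 and 11.** The bond between the alkyne and C1′ of ring C is cut, which makes the route convergent. The terminal alkyne is placed on ring A because the ring A carbon between two oxygens is easy to reach as an aldehyde carbon but not selectively as a halide. Ring C is then the simple bromide 11.

**9 from 8, 7 and 6.** The alkyne of 9 is a one-carbon homologue of aldehyde 8. The homologation has to be aprotic and cold, because an aryl pivalate ortho to a formyl group would not survive basic methanol. Before it, the tertiary alcohol of 7 is silylated so that it cannot later intercept the migrating cation, and the phenol of 6 is pivaloylated.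

**6 from 5.** The C–CHO bond is cut next to the free phenol. A magnesium phenoxide-directed formylation delivers the aldehyde only ortho to the free hydroxyl, and phenol 5 has a single open ortho position. The other open ring position, between the methoxyl and the acetal oxygen, is para to the hydroxyl and is not reached by this mechanism. This one step decides which oxygen becomes the C4 hydroxyl and which becomes O1.

**5 from 4, 3 and 2.** The two C–CH3 bonds of the tertiary carbinol are cut back to ester 4, and the chain C–C bond next to the ring is cut back to an olefination of aldehyde 2 (through 3). The aldehyde carbon of 2 becomes the benzylic CH2 of the side chain. The position of the chain between a free hydroxyl and a methoxyl is therefore fixed by the starting aldehyde, and no aromatic C-alkylation is needed.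

**2 from 1, and 11 from 10.** In 1 the hydroxyl para to the formyl group is not chelated and is the more acidic one, so it takes the methoxymethyl group selectively. Bromide 11 is the pivalate of commercial phenol 10.

## Alternatives that were turned down

**Alternative 1: ester-tethered biaryl coupling to a coumestan, then opening.** The disconnection is the C2–C1′ bond, with the C3 carbon and the ring C 2′-oxygen tied together as a lactone. In the forward step the 2-bromoaryl ester A1 of a ring A benzofuran-3-carboxylic acid meets a palladium/trialkylphosphine catalyst. Zerovalent palladium inserts into the C1′–Br bond and arylates the benzofuran C2–H intramolecularly, closing the six-membered lactone of coumestan A2.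
- For: the arylation is intramolecular, has no regiochemical question, and uses the most acidic C–H bond of a benzofuran. The tether brings the C3 carbon and the 2′-oxygen with it. On the dependability of the key bond formation this alternative is at least as strong as the chosen one.
- Against: ring B and the fully substituted benzofuran acid must exist before the key step, so the furan is made in separate steps. The C3 carbon arrives as a lactone carbonyl and must be taken down to the aldehyde. The freed 2′-phenol must be methylated after ring opening. Two benzyl ethers must be removed by hydrogenolysis close to an aldehyde. That is roughly four steps after the key step, against two here.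
- Comparison: the chosen strategy offers instead ring B closure and C3 functionalisation in one step from an open alkyne, with the C3 carbon only one oxidation away from the aldehyde.

**Alternative 2: three-component boronate 1,2-shift.** The disconnection cuts C2–C1′ and C3–CHO at once on a preformed ring A benzofuran A3. In the forward step, C2-lithiated A3 adds to the ring C pinacol boronate A4 to give a boron ate complex. A chloromethyleneiminium salt then attacks C3, ring C shifts from boron to C2, and oxidative removal of boron with hydrolysis gives aldehyde A5.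
- For: three fragments meet in one flask and the formyl group arrives at its final oxidation level. On convergence and redox economy this alternative is stronger than the chosen route.
- Against: the shift dearomatises ring B to a 2,3-dihydrobenzofuran boronate that must be re-aromatised by a formal oxidation. The electrophile must reach C3 beside the peri benzyloxy group on C4, and it could instead substitute the C2–B bond or attack the electron-rich arenes. The pairing of a benzofuranyl boronate complex with an iminium electrophile is not an established reaction. A3 also requires ring B to be built beforehand.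
- Comparison: the chosen strategy offers a key step of a documented catalytic type, at the price of one later oxidation.

**Alternative 3: benzannulation that builds ring A on a furan.** The disconnection removes ring A itself, cutting C7–C7a, C6–C7, C4–C5 and C3a–C4. In the forward step, irradiation of the furyl diazomethyl ketone A6 triggers a Wolff rearrangement to a furylketene. This adds to the 1-methoxyalkyne A7, and cyclobutenone opening, six-electron electrocyclisation onto the furan and tautomerisation give phenol A8 (Danheiser benzannulation).
- For: the polarity of the ynol ether sets the ring A pattern, and the C4 hydroxyl appears free and already distinguished from the C6 methoxyl. No aromatic substitution or selective protection is involved. On ring A regiocontrol this alternative is stronger than the chosen route, which spends eight steps preparing ring A.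
- Against: A6 is a trisubstituted furan that needs its own synthesis, and A7 is a sensitive ynol ether. The electrocyclisation must break furan aromaticity in a crowded system. The step is photochemical. C3 is again an ester, so a reduction and re-oxidation beside a free peri phenol follow, as does benzyl removal near the aldehyde.
- Comparison: the chosen strategy offers catalogue aromatic building blocks, a thermal catalytic key step and a shorter end game.

Key step: step 11

## Route

Step 1
Reactants: 1 2,4-dihydroxy-6-methoxybenzaldehyde
Product: 2 2-hydroxy-6-methoxy-4-(methoxymethoxy)benzaldehyde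
Conditions: MOMCl (1.05 equiv), i-Pr2NEt, CH2Cl2, 0 °C → rt
Reagents that add atoms: chloromethyl methyl ether, COCCl
Why: Selective O-alkylation (acetal protection); the hydroxyl para to the formyl group is the more acidic and is not hydrogen-bonded, whereas the ortho hydroxyl is chelated to the carbonyl and should stay free.

Step 2
Reactants: 2 2-hydroxy-6-methoxy-4-(methoxymethoxy)benzaldehyde
Product: 3 methyl (2E)-3-[2-hydroxy-6-methoxy-4-(methoxymethoxy)phenyl]prop-2-enoate
Conditions: Ph3P=CHCO2Me, toluene, 80 °C
Reagents that add atoms: methyl (triphenylphosphoranylidene)acetate, COC(=O)C=P(c1ccccc1)(c1ccccc1)c1ccccc1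
Why: Wittig olefination with a stabilised ylide, which tolerates the free ortho phenol and should give the E olefin; any Z olefin would lactonise, and the lactone would converge on 5 after steps 3 and 4.

Step 3
Reactants: 3 methyl (2E)-3-[2-hydroxy-6-methoxy-4-(methoxymethoxy)phenyl]prop-2-enoate
Product: 4 methyl 3-[2-hydroxy-6-methoxy-4-(methoxymethoxy)phenyl]propanoate
Conditions: H2 (1 atm), Pd/C (10 wt%), EtOAc, rt
Reagents that add atoms: none
Why: Catalytic hydrogenation of a cinnamate double bond; the aryl acetal is not a benzylic C–O bond and should not be hydrogenolysed in a neutral aprotic solvent.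

Step 4
Reactants: 4 methyl 3-[2-hydroxy-6-methoxy-4-(methoxymethoxy)phenyl]propanoate
Product: 5 2-(3-hydroxy-3-methylbutyl)-3-methoxy-5-(methoxymethoxy)phenol
Conditions: MeMgBr (4 equiv), THF, 0 °C → rt; aq. NH4Cl
Reagents that add atoms: methylmagnesium bromide, C[Mg]Br
Why: Double Grignard addition to an ester gives the tertiary carbinol; one equivalent is spent on the phenol, and the acetal is inert to the reagent.

Step 5
Reactants: 5 2-(3-hydroxy-3-methylbutyl)-3-methoxy-5-(methoxymethoxy)phenol
Product: 6 2-hydroxy-3-(3-hydroxy-3-methylbutyl)-4-methoxy-6-(methoxymethoxy)benzaldehyde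
Conditions: MgCl2, Et3N, (CH2O)n, THF, 70 °C; aq. NH4Cl
Reagents that add atoms: formaldehyde (as paraformaldehyde), C=O
Why: Magnesium-mediated ortho-formylation of a phenol (Casnati–Skattebøl type); formaldehyde is delivered within the magnesium phenoxide chelate, so only the single free ortho position reacts and the equally activated position para to the hydroxyl is left alone. A second formaldehyde oxidises the hydroxymethyl intermediate by hydride transfer.

Step 6
Reactants: 6 2-hydroxy-3-(3-hydroxy-3-methylbutyl)-4-methoxy-6-(methoxymethoxy)benzaldehyde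
Product: 7 2-formyl-6-(3-hydroxy-3-methylbutyl)-5-methoxy-3-(methoxymethoxy)phenyl pivalate
Conditions: PivCl, Et3N, DMAP (cat.), CH2Cl2, 0 °C → rt
Reagents that add atoms: pivaloyl chloride, CC(C)(C)C(Cl)=O
Why: Acylation of a phenol; the tertiary alcohol is too hindered to react with pivaloyl chloride under these conditions, so only the phenol should be esterified.

Step 7
Reactants: 7 2-formyl-6-(3-hydroxy-3-methylbutyl)-5-methoxy-3-(methoxymethoxy)phenyl pivalate
Product: 8 2-formyl-5-methoxy-3-(methoxymethoxy)-6-[3-methyl-3-(triethylsilyloxy)butyl]phenyl pivalate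
Conditions: Et3SiOTf (1.2 equiv), 2,6-lutidine, CH2Cl2, −78 °C
Reagents that add atoms: triethylsilyl trifluoromethanesulfonate, CC[Si](CC)(CC)OS(=O)(=O)C(F)(F)F
Why: Silylation of a tertiary alcohol with a silyl triflate and a hindered base; at low temperature and near-stoichiometric triflate the aryl acetal should not be attacked.

Step 8
Reactants: 8 2-formyl-5-methoxy-3-(methoxymethoxy)-6-[3-methyl-3-(triethylsilyloxy)butyl]phenyl pivalate
Product: 9 2-ethynyl-5-methoxy-3-(methoxymethoxy)-6-[3-methyl-3-(triethylsilyloxy)butyl]phenyl pivalate
Conditions: Me3SiCHN2, LiN(i-Pr)2, THF, −78 °C → rt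
Reagents that add atoms: (trimethylsilyl)diazomethane, C[Si](C)(C)C=[N+]=[N-]
Why: Colvin rearrangement: the lithiated silyl diazomethane adds to the aldehyde, Peterson elimination gives a diazoalkene, and loss of N2 with a 1,2-shift gives the terminal alkyne. The aprotic medium at −78 °C is chosen because the ortho pivalate would be lost under the basic methanol of the usual diazophosphonate homologation.

Step 9
Reactants: 10 4-bromo-3-methoxyphenol
Product: 11 4-bromo-3-methoxyphenyl pivalate
Conditions: PivCl, Et3N, DMAP (cat.), CH2Cl2, 0 °C → rt
Reagents that add atoms: pivaloyl chloride, CC(C)(C)C(Cl)=O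
Why: Acylation of a phenol; the ester also makes the aryl bromide less electron-rich, which helps oxidative addition in step 10.

Step 10
Reactants: 9 2-ethynyl-5-methoxy-3-(methoxymethoxy)-6-[3-methyl-3-(triethylsilyloxy)butyl]phenyl pivalate; 11 4-bromo-3-methoxyphenyl pivalate
Product: 12 5-methoxy-2-{[2-methoxy-4-(pivaloyloxy)phenyl]ethynyl}-3-(methoxymethoxy)-6-[3-methyl-3-(triethylsilyloxy)butyl]phenyl pivalate
Conditions: PdCl2(PhCN)2 (3 mol%), [HP(t-Bu)3]BF4 (6 mol%), CuI (2 mol%), i-Pr2NH, 1,4-dioxane, rt → 40 °C
Reagents that add atoms: none
Why: Sonogashira coupling; the bulky electron-rich trialkylphosphine allows oxidative addition into an ortho-alkoxy aryl bromide near room temperature, and the hindered secondary amine should not cleave the aryl pivalates.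

Step 11
Reactants: 12 5-methoxy-2-{[2-methoxy-4-(pivaloyloxy)phenyl]ethynyl}-3-(methoxymethoxy)-6-[3-methyl-3-(triethylsilyloxy)butyl]phenyl pivalate
Product: 13 6-methoxy-2-[2-methoxy-4-(pivaloyloxy)phenyl]-3-(methoxymethyl)-5-[3-methyl-3-(triethylsilyloxy)butyl]-1-benzofuran-4-yl pivalate
Conditions: PtCl2 (5 mol%), 1,5-cyclooctadiene (20 mol%), toluene, 40 °C
Reagents that add atoms: none
Why: Divalent platinum binds the diarylalkyne of 12, and the acetal oxygen on the neighbouring ring A carbon adds anti to the metal at the alkyne carbon that carries ring C, which forms O1–C2 and closes ring B in a 5-endo-dig mode. The resulting vinylplatinum oxonium ion expels the methoxymethyl cation, which is stabilised as an oxocarbenium ion; the electron-rich platinum-bearing C3 captures it, forming the C3–CH2 bond and releasing the catalyst, so the net change is an isomerisation. The closest known reaction type is the PtCl2-catalysed carboalkoxylation of ortho-alkynylphenyl acetals to 3-(alkoxyalkyl)benzofurans, in which an olefin additive such as 1,5-cyclooctadiene speeds up turnover. No stereocenter is formed. The selectivity needed is among three oxygens that can reach the alkyne: the pivalate oxygen on the other ortho carbon is a poor donor and carries no group that can leave as a stabilised cation, and the ring C methoxyl would give a methyloxonium ion that cannot turn over, so both additions are reversible dead ends and only the acetal oxygen leads on. The alkyne carbon attached to ring C is also the more electrophilic one, because the ortho methoxyl of ring C stabilises positive charge there. The silyl ether keeps the tertiary hydroxyl from intercepting the methoxymethyl cation.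

Step 12
Reactants: 13 6-methoxy-2-[2-methoxy-4-(pivaloyloxy)phenyl]-3-(methoxymethyl)-5-[3-methyl-3-(triethylsilyloxy)butyl]-1-benzofuran-4-yl pivalate
Product: 14 3-formyl-6-methoxy-2-[2-methoxy-4-(pivaloyloxy)phenyl]-5-[3-methyl-3-(triethylsilyloxy)butyl]-1-benzofuran-4-yl pivalate
Conditions: DDQ (1.5 equiv), CH2Cl2/pH 7 phosphate buffer (10:1), 0 °C → rt
Reagents that add atoms: water, O
Why: Oxidation of an electron-rich benzylic methyl ether by hydride abstraction; the cation at the C3 methylene is stabilised by O1, ring C and the ether oxygen, water adds, and the hemiacetal loses methanol to give the aldehyde. Both phenols are masked as esters, which protects the rings from the quinone, and the benzylic CH2 of the C5 chain has no α-oxygen and should react much more slowly.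

Step 13
Reactants: 14 3-formyl-6-methoxy-2-[2-methoxy-4-(pivaloyloxy)phenyl]-5-[3-methyl-3-(triethylsilyloxy)butyl]-1-benzofuran-4-yl pivalate
Product: 16 Ebenfuran VI (4-hydroxy-2-(4-hydroxy-2-methoxyphenyl)-5-(3-hydroxy-3-methylbutyl)-6-methoxy-1-benzofuran-3-carbaldehyde), via bisphenol triethylsilyl ether 15 (not isolated)
Conditions: K2CO3, MeOH, 40 °C, Ar; then 1 M aq. HCl to pH 1–2, rt
Reagents that add atoms: none
Why: Methanolysis of two aryl esters (phenoxide is a good leaving group even from the hindered C4 ester) followed by acid-catalysed cleavage of the silyl ether in the same flask. Dilute acid at room temperature should not ionise the tertiary alcohol, and the chelated aldehyde is untouched.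

## Compound list

1 | 2,4-dihydroxy-6-methoxybenzaldehyde | COc1cc(O)cc(O)c1C=O | starting material
2 | 2-hydroxy-6-methoxy-4-(methoxymethoxy)benzaldehyde | COCOc1cc(O)c(C=O)c(OC)c1 | intermediate
3 | methyl (2E)-3-[2-hydroxy-6-methoxy-4-(methoxymethoxy)phenyl]prop-2-enoate | COCOc1cc(O)c(/C=C/C(=O)OC)c(OC)c1 | intermediate
4 | methyl 3-[2-hydroxy-6-methoxy-4-(methoxymethoxy)phenyl]propanoate | COCOc1cc(O)c(CCC(=O)OC)c(OC)c1 | intermediate
5 | 2-(3-hydroxy-3-methylbutyl)-3-methoxy-5-(methoxymethoxy)phenol | COCOc1cc(O)c(CCC(C)(C)O)c(OC)c1 | intermediate
6 | 2-hydroxy-3-(3-hydroxy-3-methylbutyl)-4-methoxy-6-(methoxymethoxy)benzaldehyde | COCOc1cc(OC)c(CCC(C)(C)O)c(O)c1C=O | intermediate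
7 | 2-formyl-6-(3-hydroxy-3-methylbutyl)-5-methoxy-3-(methoxymethoxy)phenyl pivalate | COCOc1cc(OC)c(CCC(C)(C)O)c(OC(=O)C(C)(C)C)c1C=O | intermediate
8 | 2-formyl-5-methoxy-3-(methoxymethoxy)-6-[3-methyl-3-(triethylsilyloxy)butyl]phenyl pivalate | COCOc1cc(OC)c(CCC(C)(C)O[Si](CC)(CC)CC)c(OC(=O)C(C)(C)C)c1C=O | intermediate
9 | 2-ethynyl-5-methoxy-3-(methoxymethoxy)-6-[3-methyl-3-(triethylsilyloxy)butyl]phenyl pivalate | COCOc1cc(OC)c(CCC(C)(C)O[Si](CC)(CC)CC)c(OC(=O)C(C)(C)C)c1C#C | intermediate
10 | 4-bromo-3-methoxyphenol | COc1cc(O)ccc1Br | starting material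
11 | 4-bromo-3-methoxyphenyl pivalate | COc1cc(OC(=O)C(C)(C)C)ccc1Br | intermediate
12 | 5-methoxy-2-{[2-methoxy-4-(pivaloyloxy)phenyl]ethynyl}-3-(methoxymethoxy)-6-[3-methyl-3-(triethylsilyloxy)butyl]phenyl pivalate | COCOc1cc(OC)c(CCC(C)(C)O[Si](CC)(CC)CC)c(OC(=O)C(C)(C)C)c1C#Cc1ccc(OC(=O)C(C)(C)C)cc1OC | intermediate
13 | 6-methoxy-2-[2-methoxy-4-(pivaloyloxy)phenyl]-3-(methoxymethyl)-5-[3-methyl-3-(triethylsilyloxy)butyl]-1-benzofuran-4-yl pivalate | COCc1c(-c2ccc(OC(=O)C(C)(C)C)cc2OC)oc2cc(OC)c(CCC(C)(C)O[Si](CC)(CC)CC)c(OC(=O)C(C)(C)C)c12 | intermediate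
14 | 3-formyl-6-methoxy-2-[2-methoxy-4-(pivaloyloxy)phenyl]-5-[3-methyl-3-(triethylsilyloxy)butyl]-1-benzofuran-4-yl pivalate | O=Cc1c(-c2ccc(OC(=O)C(C)(C)C)cc2OC)oc2cc(OC)c(CCC(C)(C)O[Si](CC)(CC)CC)c(OC(=O)C(C)(C)C)c12 | intermediate
15 | 4-hydroxy-2-(4-hydroxy-2-methoxyphenyl)-6-methoxy-5-[3-methyl-3-(triethylsilyloxy)butyl]-1-benzofuran-3-carbaldehyde | O=Cc1c(-c2ccc(O)cc2OC)oc2cc(OC)c(CCC(C)(C)O[Si](CC)(CC)CC)c(O)c12 | intermediate
16 | Ebenfuran VI, 4-hydroxy-2-(4-hydroxy-2-methoxyphenyl)-5-(3-hydroxy-3-methylbutyl)-6-methoxy-1-benzofuran-3-carbaldehyde | COc1cc(O)ccc1-c1oc2cc(OC)c(CCC(C)(C)O)c(O)c2c1C=O | target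

## Step count and risk

Total step count: 13. Longest linear sequence: 12 steps (steps 1 to 8 and 10 to 13); step 9 prepares the ring C partner.

**Step 11 (key step).** Turnover may be slow because the alkyne is shielded by three ortho substituents. The methoxymethyl cation may also be lost to an outside nucleophile, so that C3 is protonated instead of alkylated. Reversible addition of the ring C methoxyl or the pivalate carbonyl to the activated alkyne could tie up the catalyst.
Fallback, from 12 to 16:
- HCl in MeOH at 40 °C removes the acetal and the silyl ether and should give 3-hydroxy-6-(3-hydroxy-3-methylbutyl)-5-methoxy-2-{[2-methoxy-4-(pivaloyloxy)phenyl]ethynyl}phenyl pivalate F1.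
- I2 and NaHCO3 in MeCN then close ring B by iodocyclisation of the free phenol, the only strongly nucleophilic oxygen, to give 5-(3-hydroxy-3-methylbutyl)-3-iodo-6-methoxy-2-[2-methoxy-4-(pivaloyloxy)phenyl]-1-benzofuran-4-yl pivalate F2.
- Reductive carbonylation with PdCl2(dppp), CO, Et3SiH and Na2CO3 in DMF turns the C3 iodide into the aldehyde 3-formyl-5-(3-hydroxy-3-methylbutyl)-6-methoxy-2-[2-methoxy-4-(pivaloyloxy)phenyl]-1-benzofuran-4-yl pivalate F3.
- The carbonate methanolysis of step 13, without the acid stage, brings F3 to 16.

**Step 8.** The lithiated reagent, or the benzylic alkoxide formed after its addition, may attack the neighbouring pivalate, so that the acyl group is transferred or lost before the elimination to the alkyne.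
Fallback, from 6 to 9:
- Allyl bromide and K2CO3 in DMF give 3-(3-hydroxy-3-methylbutyl)-4-methoxy-6-(methoxymethoxy)-2-(prop-2-en-1-yloxy)benzaldehyde F4.
- Ohira–Bestmann homologation (dimethyl (1-diazo-2-oxopropyl)phosphonate, K2CO3, MeOH), now harmless because no ester is present, gives 4-[3-ethynyl-6-methoxy-4-(methoxymethoxy)-2-(prop-2-en-1-yloxy)phenyl]-2-methylbutan-2-ol F5.
- Pd(PPh3)4 and morpholine in THF remove the allyl group to give 2-ethynyl-6-(3-hydroxy-3-methylbutyl)-5-methoxy-3-(methoxymethoxy)phenol F6.
- PivCl, Et3N and DMAP give 2-ethynyl-6-(3-hydroxy-3-methylbutyl)-5-methoxy-3-(methoxymethoxy)phenyl pivalate F7.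
- Et3SiOTf and 2,6-lutidine return the route to 9.

**Step 10.** Oxidative addition into the ortho-alkoxy aryl bromide may be slow, which would leave time for copper-mediated oxidative dimerisation of the hindered alkyne.
Fallback with reversed polarity, from 9 and 11 to 12:
- NBS and catalytic AgNO3 in acetone convert 9 into 2-(bromoethynyl)-5-methoxy-3-(methoxymethoxy)-6-[3-methyl-3-(triethylsilyloxy)butyl]phenyl pivalate F8.
- Miyaura borylation of 11 (B2pin2, PdCl2(dppf), KOAc, dioxane, 80 °C) gives 3-methoxy-4-(4,4,5,5-tetramethyl-1,3,2-dioxaborolan-2-yl)phenyl pivalate F9.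
- Suzuki-type alkynylation of F9 with F8 (PdCl2(dppf), CsF, THF, 50 °C) gives 12.

**Step 12.** Hydride abstraction may be slowed by the peri pivalate, and electron-transfer oxidation of the electron-rich rings may compete. Loss of the silyl ether in the acidic medium would be harmless.
Fallback, from 13 to 16:
- Dilute aqueous HCl in THF at 40 °C exchanges the stabilised benzylic ether by ionisation and water capture, and removes the silyl group, to give 5-(3-hydroxy-3-methylbutyl)-3-(hydroxymethyl)-6-methoxy-2-[2-methoxy-4-(pivaloyloxy)phenyl]-1-benzofuran-4-yl pivalate F10.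
- MnO2 in CH2Cl2 oxidises the benzylic alcohol to the silyl-free aldehyde 3-formyl-5-(3-hydroxy-3-methylbutyl)-6-methoxy-2-[2-methoxy-4-(pivaloyloxy)phenyl]-1-benzofuran-4-yl pivalate F3.
- The carbonate methanolysis of step 13 gives 16.

## Further compounds

F1 | step 11 | 3-hydroxy-6-(3-hydroxy-3-methylbutyl)-5-methoxy-2-{[2-methoxy-4-(pivaloyloxy)phenyl]ethynyl}phenyl pivalate | Oc1cc(OC)c(CCC(C)(C)O)c(OC(=O)C(C)(C)C)c1C#Cc1ccc(OC(=O)C(C)(C)C)cc1OC
F2 | step 11 | 5-(3-hydroxy-3-methylbutyl)-3-iodo-6-methoxy-2-[2-methoxy-4-(pivaloyloxy)phenyl]-1-benzofuran-4-yl pivalate | Ic1c(-c2ccc(OC(=O)C(C)(C)C)cc2OC)oc2cc(OC)c(CCC(C)(C)O)c(OC(=O)C(C)(C)C)c12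
F3 | step 11 | 3-formyl-5-(3-hydroxy-3-methylbutyl)-6-methoxy-2-[2-methoxy-4-(pivaloyloxy)phenyl]-1-benzofuran-4-yl pivalate | O=Cc1c(-c2ccc(OC(=O)C(C)(C)C)cc2OC)oc2cc(OC)c(CCC(C)(C)O)c(OC(=O)C(C)(C)C)c12
F4 | step 8 | 3-(3-hydroxy-3-methylbutyl)-4-methoxy-6-(methoxymethoxy)-2-(prop-2-en-1-yloxy)benzaldehyde | COCOc1cc(OC)c(CCC(C)(C)O)c(OCC=C)c1C=O
F5 | step 8 | 4-[3-ethynyl-6-methoxy-4-(methoxymethoxy)-2-(prop-2-en-1-yloxy)phenyl]-2-methylbutan-2-ol | COCOc1cc(OC)c(CCC(C)(C)O)c(OCC=C)c1C#C
F6 | step 8 | 2-ethynyl-6-(3-hydroxy-3-methylbutyl)-5-methoxy-3-(methoxymethoxy)phenol | COCOc1cc(OC)c(CCC(C)(C)O)c(O)c1C#C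
F7 | step 8 | 2-ethynyl-6-(3-hydroxy-3-methylbutyl)-5-methoxy-3-(methoxymethoxy)phenyl pivalate | COCOc1cc(OC)c(CCC(C)(C)O)c(OC(=O)C(C)(C)C)c1C#C
F8 | step 10 | 2-(bromoethynyl)-5-methoxy-3-(methoxymethoxy)-6-[3-methyl-3-(triethylsilyloxy)butyl]phenyl pivalate | COCOc1cc(OC)c(CCC(C)(C)O[Si](CC)(CC)CC)c(OC(=O)C(C)(C)C)c1C#CBr
F9 | step 10 | 3-methoxy-4-(4,4,5,5-tetramethyl-1,3,2-dioxaborolan-2-yl)phenyl pivalate | COc1cc(OC(=O)C(C)(C)C)ccc1B1OC(C)(C)C(C)(C)O1
F10 | step 12 | 5-(3-hydroxy-3-methylbutyl)-3-(hydroxymethyl)-6-methoxy-2-[2-methoxy-4-(pivaloyloxy)phenyl]-1-benzofuran-4-yl pivalate | OCc1c(-c2ccc(OC(=O)C(C)(C)C)cc2OC)oc2cc(OC)c(CCC(C)(C)O)c(OC(=O)C(C)(C)C)c12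
A1 | alternative 1 | 5-(benzyloxy)-2-bromophenyl 4-(benzyloxy)-5-(3-hydroxy-3-methylbutyl)-6-methoxy-1-benzofuran-3-carboxylate | O=C(Oc1cc(OCc2ccccc2)ccc1Br)c1coc2cc(OC)c(CCC(C)(C)O)c(OCc3ccccc3)c12
A2 | alternative 1 | 3,7-bis(benzyloxy)-8-(3-hydroxy-3-methylbutyl)-9-methoxy-6H-[1]benzofuro[3,2-c]chromen-6-one | O=C1Oc2cc(OCc3ccccc3)ccc2-c2oc3cc(OC)c(CCC(C)(C)O)c(OCc4ccccc4)c3c21
A3 | alternative 2 | 4-(benzyloxy)-6-methoxy-5-[3-methyl-3-(triethylsilyloxy)butyl]-1-benzofuran | COc1cc2occc2c(OCc2ccccc2)c1CCC(C)(C)O[Si](CC)(CC)CC
A4 | alternative 2 | 2-[4-(benzyloxy)-2-methoxyphenyl]-4,4,5,5-tetramethyl-1,3,2-dioxaborolane | COc1cc(OCc2ccccc2)ccc1B1OC(C)(C)C(C)(C)O1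
A5 | alternative 2 | 4-(benzyloxy)-2-[4-(benzyloxy)-2-methoxyphenyl]-6-methoxy-5-[3-methyl-3-(triethylsilyloxy)butyl]-1-benzofuran-3-carbaldehyde | O=Cc1c(-c2ccc(OCc3ccccc3)cc2OC)oc2cc(OC)c(CCC(C)(C)O[Si](CC)(CC)CC)c(OCc3ccccc3)c12
A6 | alternative 3 | methyl 2-[4-(benzyloxy)-2-methoxyphenyl]-5-(2-diazoacetyl)furan-3-carboxylate | COC(=O)c1cc(C(=O)C=[N+]=[N-])oc1-c1ccc(OCc2ccccc2)cc1OC
A7 | alternative 3 | 1-methoxy-5-methyl-5-(triethylsilyloxy)hex-1-yne | COC#CCCC(C)(C)O[Si](CC)(CC)CC
A8 | alternative 3 | methyl 2-[4-(benzyloxy)-2-methoxyphenyl]-4-hydroxy-6-methoxy-5-[3-methyl-3-(triethylsilyloxy)butyl]-1-benzofuran-3-carboxylate | COC(=O)c1c(-c2ccc(OCc3ccccc3)cc2OC)oc2cc(OC)c(CCC(C)(C)O[Si](CC)(CC)CC)c(O)c12
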